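The north-east flask ran for 12 h and the south flask for 15 h on the same charges, so I asked what the extra time could still buy.

- north-east: starting material 0.82 M; partner 2.46 M; second substrate 0.164 M; protic impurity 0.164 M; time 12 h
- south: starting material 0.82 M; partner 2.46 M; second substrate 0.164 M; protic impurity 0.164 M; time 15 h

    starting material + partner → target (k1 = 0.0017 M⁻¹ min⁻¹)
    second substrate + partner → second product (k2 = 2.0 × 10⁻⁴ M⁻¹ min⁻¹)
    starting material + protic impurity → quenched substrate (k3 = 0.013 M⁻¹ min⁻¹)
    second substrate ⇌ dormant form (K4 = 6.0, k4 = 0.0020 min⁻¹)
    partner → decomposed reagent (k5 = 1.6 × 10⁻⁴ min⁻¹)

* which of these there is most of at the end, counted by the starting material in it, north-east (target / starting material)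
* which of these there is most of at the end, counted by the starting material in it, south (target / starting material)
* final amount of the leader among these, as a percentage of the starting material charged, in north-east
* final amount of the leader among these, as a percentage of the starting material charged, in south

Starting material has two exits, to target and to quenched substrate, so I followed one molecule. Its two branches are pseudo-first-order at any moment, and at the charge they run at 0.00418 min⁻¹ and 0.00213 min⁻¹, which gives 66.2%. I call this the fork share: the target branch's rate constant times partner, divided by that term plus the quench branch's rate constant times protic impurity. Starting material doesn't appear in it.

But that share can't last. Quenching 33.8% of the starting material would take 0.277 M of protic impurity, more than the 0.164 M charged. So the impurity falls and the fork tilts towards target. Each impurity molecule quenches one substrate molecule, so the charge caps quenched substrate at 20.0%.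

Partner is consumed by coupling as well as by decay, and in south the coupling starts at 8.7 times the decay, so its concentration has to fall; I still held it at its charge, as a crude simplification for a reckoning by hand. Starting material then halves every 2.76 h, leaving 4.92% north-east and 2.32% south. Subtracting these and the cap, I committed to target leading at 75.1% north-east and 77.7% south, knowing that both approximations erred, in opposite directions.

The forecast gave target at 75% north-east and target at 78% south, holding that starting material “goes either to target or to quenching”.

In north-east the simulation gave target at 75.1%. In south it gave target at 77.7%. North-east kept 6.87% of its starting material and quenched 18.0%, so my two errors had cancelled. Quenching is the main reason target fell short: with it struck out, south reached 93.1%. South's fork share climbed to 93.1% by the end, and target held 81.0% of target plus quenched substrate, between the two shares. A neighbour of south with 0.33 M of starting material began at the same 66.2% and ended at 77.0%, and its target held 72.3% of the two.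

Its constants are made up; the rest is arithmetic.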